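**Retrosynthetic overview**
- Rings: A carries the methoxy group, B is the meta-linked ring on the oxygen of A, C is the phenol ring, D is the para-linked ring. The target comes from its ring C O-benzyl ether by hydrogenolysis.
- Key disconnection: both ArCH2–CH2Ar bridges (B–C and A–D) are traced back to ArCH2–NH–CH2Ar. One double nitrogen deletion contracts a 20-membered diaza-macrocycle to the 18-membered carbon frame. It makes the only two C–C bonds of the route, among them the ring-closing bond between the benzylic carbons of rings B and C.
- Enabling feature: all four bridge atoms are primary benzylic CH2 carbons without β-hydrogen. They sit on ring B meta to its ether oxygen, on ring C para to the phenolic oxygen, on ring A ortho to its ether oxygen and on ring D para to its ether oxygen. Each loss of N2 therefore leaves a stabilised benzyl/benzyl radical pair that can only recombine.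
- The diaza-macrocycle comes from two reductive aminations: ring A CHO with ring D CH2NH2 (intermolecular), then ring B CH2NH2 with ring C CHO (ring closure). The two halves come from two SNAr diaryl ether syntheses on four commercial arenes.
- Order of ring formation: 20-membered ring (step 6), then the 19- and 18-membered rings (both in step 7).

Key step: step 7

Assumption: the target has no stereocentre and its 18-membered ring is taken as conformationally mobile, so no atropisomer has to be controlled.

**Step 1**
Reactants: 1 2-fluoro-3-methoxybenzaldehyde; 2 tert-butyl N-[(3-hydroxyphenyl)methyl]carbamate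
Product: 3 tert-butyl N-{[3-(2-formyl-6-methoxyphenoxy)phenyl]methyl}carbamate
Conditions: K2CO3, DMF, 110 °C
Reagents that add atoms: none
Why: Nucleophilic aromatic substitution (SNAr), in which the formyl group ortho to fluorine stabilises the Meisenheimer adduct, the phenoxide of 2 is the only strong nucleophile, and K2CO3 does not deprotonate the carbamate N–H.

**Step 2**
Reactants: 4 4-fluorobenzonitrile; 5 4-(benzyloxy)-3-hydroxybenzaldehyde
Product: 6 4-[2-(benzyloxy)-5-formylphenoxy]benzonitrile
Conditions: K2CO3, DMF, 120 °C
Reagents that add atoms: none
Why: SNAr, in which the phenoxide of 5 displaces the fluoride para to the nitrile; the other oxygen of 5 is blocked as the benzyl ether, so ring C is joined to ring D only through its 3-oxygen.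

**Step 3**
Reactants: 6 4-[2-(benzyloxy)-5-formylphenoxy]benzonitrile
Product: 7 4-[2-(benzyloxy)-5-(1,3-dioxolan-2-yl)phenoxy]benzonitrile
Conditions: ethylene glycol, p-TsOH·H2O (cat.), toluene, reflux, Dean–Stark trap
Reagents that add atoms: ethylene glycol, OCCO
Why: Acid-catalysed acetalisation with azeotropic removal of water masks the ring C aldehyde against hydride and against the amine made in the next step, while nitrile and benzyl ether are inert.

**Step 4**
Reactants: 7 4-[2-(benzyloxy)-5-(1,3-dioxolan-2-yl)phenoxy]benzonitrile
Product: 8 {4-[2-(benzyloxy)-5-(1,3-dioxolan-2-yl)phenoxy]phenyl}methanamine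
Conditions: LiAlH4, THF, 0 °C to reflux; then H2O, aq. NaOH
Reagents that add atoms: none
Why: Hydride reduction of an aryl nitrile to the primary benzylic amine; dioxolane, benzyl ether and diaryl ether do not react with LiAlH4, and the basic work-up keeps the acetal.

**Step 5**
Reactants: 3 tert-butyl N-{[3-(2-formyl-6-methoxyphenoxy)phenyl]methyl}carbamate; 8 {4-[2-(benzyloxy)-5-(1,3-dioxolan-2-yl)phenoxy]phenyl}methanamine
Product: 10 open-chain secondary amine (ring A CH2–NH–CH2 ring D; ring B CH2NHBoc; ring C dioxolane), via open-chain E-aldimine 9 (not isolated)
Conditions: MeOH, 3 Å molecular sieves, rt; then NaBH4, 0 °C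
Reagents that add atoms: none
Why: Stepwise reductive amination, in which condensation to the aldimine is completed before the hydride is added; this prevents double alkylation, and NaBH4 leaves carbamate and acetal untouched.

**Step 6**
Reactants: 10 open-chain secondary amine
Product: 13 diaza-macrocycle (20-membered; both bridges CH2–NH–CH2; ring C oxygen benzylated), via amino aldehyde 11 (not isolated), via macrocyclic E-aldimine 12 (not isolated)
Conditions: TFA, CH2Cl2, H2O, rt, evaporate; then slow addition to Et3N, 4 Å molecular sieves, CH2Cl2–MeOH (1 mM), rt; then NaBH4, 0 °C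
Reagents that add atoms: none
Why: Acidolysis removes the Boc group and hydrolyses the dioxolane in one pot and macrocyclic reductive amination follows, in which reversible imine formation at high dilution lets open oligomers revert to the 20-membered E-imine before NaBH4 fixes it, while the internal secondary amine could only close a strained 11-membered para-bridged ring.

**Step 7**
Reactants: 13 diaza-macrocycle
Product: 17 O-benzyl ether of the target (18-membered ring; both bridges CH2–CH2), via first isodiazene 14 (not isolated), via ring-contracted monoamine 15 (not isolated), via second isodiazene 16 (not isolated)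
Conditions: anomeric amide N-(benzyloxy)-N-(pivaloyloxy)-4-(trifluoromethyl)benzamide (3 equiv), THF, 45 °C
Reagents that add atoms: none
Why: Each secondary nitrogen displaces pivalate at the amide nitrogen of the reagent and benzyl 4-(trifluoromethyl)benzoate is then expelled, which leaves an isodiazene (14, later 16) that loses N2 to a singlet benzyl/benzyl radical pair, and the pair collapses in the solvent cage to the CH2–CH2 bond. The closest known reaction type is the nitrogen deletion of secondary dibenzylamines to bibenzyls and of cyclic benzylic amines to ring-contracted carbocycles with this same anomeric amide. The less hindered nitrogen between rings B and C should react first, so radical recombination of the benzylic carbons of rings B and C closes the 19-membered ring of 15, and the same recombination between rings A and D then closes the 18-membered ring of 17; the order has no influence on the product. No stereocentre is formed. The step needs recombination to win over hydrazone tautomerisation, hydrogen abstraction and escape of the radical ends, and the substrate secures this because all four carbons are primary, benzylic and free of β-hydrogen (fast loss of N2, no disproportionation) and because the two radical ends stay tied to each other by the rest of the ring. As the two extrusions are separated in time, one bridge and both diaryl ethers always hold the halves in register, so no A–C or B–D crossover is expected.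

**Step 8**
Reactants: 17 O-benzyl ether of the target
Product: 18 target macrocycle CNP0309263.0
Conditions: H2 (1 atm), Pd/C, EtOAc–EtOH, rt
Reagents that add atoms: none
Why: Hydrogenolysis of the benzyl aryl ether over palladium frees the ring C phenol, while the diaryl ethers, the methyl ether and the bibenzyl bridges are inert under one atmosphere of hydrogen.

**Compound list**
1 | 2-fluoro-3-methoxybenzaldehyde | COc1cccc(C=O)c1F | starting material
2 | tert-butyl N-[(3-hydroxyphenyl)methyl]carbamate | CC(C)(C)OC(=O)NCc1cccc(O)c1 | starting material
3 | tert-butyl N-{[3-(2-formyl-6-methoxyphenoxy)phenyl]methyl}carbamate (rings A and B) | COc1cccc(C=O)c1Oc1cccc(CNC(=O)OC(C)(C)C)c1 | intermediate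
4 | 4-fluorobenzonitrile | N#Cc1ccc(F)cc1 | starting material
5 | 4-(benzyloxy)-3-hydroxybenzaldehyde | O=Cc1ccc(OCc2ccccc2)c(O)c1 | starting material
6 | 4-[2-(benzyloxy)-5-formylphenoxy]benzonitrile (rings C and D) | N#Cc1ccc(Oc2cc(C=O)ccc2OCc2ccccc2)cc1 | intermediate
7 | 4-[2-(benzyloxy)-5-(1,3-dioxolan-2-yl)phenoxy]benzonitrile | N#Cc1ccc(Oc2cc(C3OCCO3)ccc2OCc2ccccc2)cc1 | intermediate
8 | {4-[2-(benzyloxy)-5-(1,3-dioxolan-2-yl)phenoxy]phenyl}methanamine | NCc1ccc(Oc2cc(C3OCCO3)ccc2OCc2ccccc2)cc1 | intermediate
9 | open-chain E-aldimine from 3 and 8 (ring A CH=N–CH2 ring D) | COc1cccc(/C=N/Cc2ccc(Oc3cc(C4OCCO4)ccc3OCc3ccccc3)cc2)c1Oc1cccc(CNC(=O)OC(C)(C)C)c1 | intermediate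
10 | open-chain secondary amine (ring A CH2–NH–CH2 ring D; ring B CH2NHBoc; ring C dioxolane) | COc1cccc(CNCc2ccc(Oc3cc(C4OCCO4)ccc3OCc3ccccc3)cc2)c1Oc1cccc(CNC(=O)OC(C)(C)C)c1 | intermediate
11 | open-chain amino aldehyde (ring B CH2NH2; ring C CHO), handled as its bis(trifluoroacetate) and drawn as the free base | COc1cccc(CNCc2ccc(Oc3cc(C=O)ccc3OCc3ccccc3)cc2)c1Oc1cccc(CN)c1 | intermediate
12 | 20-membered macrocyclic E-aldimine (ring B CH2–N=CH ring C) | COc1cccc2c1Oc1cccc(c1)C/N=C/c1ccc(OCc3ccccc3)c(c1)Oc1ccc(cc1)CNC2 | intermediate
13 | 20-membered diaza-macrocycle (both bridges CH2–NH–CH2; ring C O-benzyl) | COc1cccc2c1Oc1cccc(c1)CNCc1ccc(OCc3ccccc3)c(c1)Oc1ccc(cc1)CNC2 | intermediate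
14 | isodiazene at the nitrogen between rings B and C | COc1cccc2c1Oc1cccc(c1)C[N+](=[N-])Cc1ccc(OCc3ccccc3)c(c1)Oc1ccc(cc1)CNC2 | intermediate
15 | 19-membered monoamine (B–C bridge CH2–CH2; A–D bridge CH2–NH–CH2) | COc1cccc2c1Oc1cccc(c1)CCc1ccc(OCc3ccccc3)c(c1)Oc1ccc(cc1)CNC2 | intermediate
16 | isodiazene at the nitrogen between rings A and D | COc1cccc2c1Oc1cccc(c1)CCc1ccc(OCc3ccccc3)c(c1)Oc1ccc(cc1)C[N+](=[N-])C2 | intermediate
17 | O-benzyl ether of the target (18-membered macrocycle) | COc1cccc2c1Oc1cccc(c1)CCc1ccc(OCc3ccccc3)c(c1)Oc1ccc(cc1)CC2 | intermediate
18 | target macrocycle CNP0309263.0 | COc1cccc2c1Oc1cccc(c1)CCc1ccc(O)c(c1)Oc1ccc(cc1)CC2 | target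

**Step count**
- Total step count: 8.
- Longest linear sequence: 7 (steps 2, 3, 4, 5, 6, 7, 8).

**Steps most likely to fail**

Step 7, double nitrogen deletion.
- What may go wrong: amination of the more hindered nitrogen beside ring A may stall, or an isodiazene may tautomerise to a hydrazone before it loses N2. The contraction would then stop halfway.
- Fallback: it sets out from 13 and generates the nitrogen-extruding species by reduction instead of electrophilic amination.
- tert-Butyl nitrite in CH2Cl2 should convert both N–H groups into the bis(N-nitrosamine) F1.
- Na2S2O4 and NaOH in aqueous ethanol at 60 °C should then reduce each N-nitroso group to the N-amino level. From there N2 is lost and the benzylic carbons join; this behaviour is long known for N-nitrosodibenzylamines, which give bibenzyls.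
- The fallback comes back to the route at 17.

Step 6, macrocyclic reductive amination.
- What may go wrong: intermolecular condensation may outrun ring closure, or the internal secondary amine may capture the aldehyde as an aminal or iminium ion. Either would lead to oligomeric tertiary amines.
- Fallback: it sets out from 10 and removes the competing nitrogen before the ring is closed.
- One equivalent of the same anomeric amide (THF, 45 °C; the carbamate N–H does not react) should pass through the open-chain isodiazene F2 to the open-chain bibenzyl carbamate F3.
- TFA, CH2Cl2 and H2O should then give the amino aldehyde F4.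
- High dilution with Et3N and molecular sieves should give the 19-membered E-aldimine F5, and NaBH4 the 19-membered monoamine F6.
- A single nitrogen deletion through the isodiazene F7 then closes the 18-membered ring between the benzylic carbons of rings B and C.
- The fallback comes back to the route at 17.

Step 1, SNAr at the flanked fluoride.
- What may go wrong: substitution may be slow because the carbon that bears fluorine lies between the methoxy and the formyl group. Prolonged heating may then cause thermal loss of the Boc group and degradation of the aldehyde.
- Fallback: it sets out from 2 and replaces the addition–elimination mechanism by a copper-catalysed Ullmann ether synthesis.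
- Phenol 2 is coupled with commercial 2-bromo-3-methoxybenzaldehyde (CuI, N,N-dimethylglycine, Cs2CO3, dioxane, 90 °C). The ortho carbonyl group assists the coupling.
- This gives 3 directly, so the fallback comes back to the route at 3.

**Further compounds**
F1 | step 7 | bis(N-nitrosamine) of 13 | COc1cccc2c1Oc1cccc(c1)CN(N=O)Cc1ccc(OCc3ccccc3)c(c1)Oc1ccc(cc1)CN(N=O)C2
F2 | step 6 | open-chain isodiazene from 10 | COc1cccc(C[N+](=[N-])Cc2ccc(Oc3cc(C4OCCO4)ccc3OCc3ccccc3)cc2)c1Oc1cccc(CNC(=O)OC(C)(C)C)c1
F3 | step 6 | open-chain bibenzyl carbamate (A–D bridge CH2–CH2; ring B CH2NHBoc; ring C dioxolane) | COc1cccc(CCc2ccc(Oc3cc(C4OCCO4)ccc3OCc3ccccc3)cc2)c1Oc1cccc(CNC(=O)OC(C)(C)C)c1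
F4 | step 6 | amino aldehyde (A–D bridge CH2–CH2; ring B CH2NH2; ring C CHO) | COc1cccc(CCc2ccc(Oc3cc(C=O)ccc3OCc3ccccc3)cc2)c1Oc1cccc(CN)c1
F5 | step 6 | 19-membered E-aldimine (ring B CH2–N=CH ring C) | COc1cccc2c1Oc1cccc(c1)C/N=C/c1ccc(OCc3ccccc3)c(c1)Oc1ccc(cc1)CC2
F6 | step 6 | 19-membered monoamine (B–C bridge CH2–NH–CH2; A–D bridge CH2–CH2) | COc1cccc2c1Oc1cccc(c1)CNCc1ccc(OCc3ccccc3)c(c1)Oc1ccc(cc1)CC2
F7 | step 6 | isodiazene from F6 | COc1cccc2c1Oc1cccc(c1)C[N+](=[N-])Cc1ccc(OCc3ccccc3)c(c1)Oc1ccc(cc1)CC2
F0 | step 1 | none | none
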